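**Plan**

- Retrosynthesis: the target, (2S)-5-hydroxy-7-methoxy-6-prenyl-2-(3,4,5-trimethoxyphenyl)chroman-4-one, is first masked (5-OH as a MOM ether, C4=O as a spiro-1,3-dithiane); ring C is then cut at C3–C4 and at O1–C8a in one stroke.
- Enabling feature: in ring C the acyl carbon C4 and the ether carbon C8a are ortho neighbours on ring A, and C3–C2–O1 is the C–C–O triad of an aryl oxirane. With C4 as a lithiated dithiane (nucleophile) and C8a–F (electrophile), ring A becomes a 1,3-donor/acceptor that annulates the oxirane ([3+3]).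
- The dithiane is a temporary ring that is not in the target: it inverts the polarity of C4 and, by removing the carbonyl, shuts off the enolate-triggered ring opening (retro-oxa-Michael) that racemises flavanones in base.
- Forward: ring A is dressed first (SNAr of one fluoride of a symmetric 2,6-difluorobenzaldehyde by a 1,1-dimethylallyl alkoxide, Claisen shift placing prenyl at C6 and OH at C5, dithiane, MOM); the oxirane is made separately; ring C is closed in the key step; the two helpers are then removed.
- Stereochemistry: the only stereocentre, C2, is set by CBS reduction of an α-bromo ketone and carried through the (R)-oxirane; its C–O bond is never broken, so it becomes (2S) in the flavanone by a change of descriptor only.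

Key step: step 7

Remark: the target SMILES is read as the (2S)-flavanone; 2,6-difluoro-4-methoxybenzaldehyde, 2-methylbut-3-en-2-ol and 2-bromo-1-(3,4,5-trimethoxyphenyl)ethan-1-one are taken as commercial.

**Route**

Step 1
Reactants: 1 2,6-difluoro-4-methoxybenzaldehyde; 2 2-methylbut-3-en-2-ol
Product: 3 2-fluoro-4-methoxy-6-[(2-methylbut-3-en-2-yl)oxy]benzaldehyde
Conditions: NaH, THF, 0 °C → rt (alkoxide of 2); then 1, THF/DMF, −10 → 0 °C
Reagents that add atoms: none
Why: Nucleophilic aromatic substitution (SNAr): the formyl group activates both equivalent ortho fluorides, the tertiary alkoxide cannot transfer hydride to the aldehyde, and the first alkoxy group deactivates the ring so that substitution should stop at the monoether.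

Step 2
Reactants: 3 2-fluoro-4-methoxy-6-[(2-methylbut-3-en-2-yl)oxy]benzaldehyde
Product: 4 6-fluoro-2-hydroxy-4-methoxy-3-(3-methylbut-2-en-1-yl)benzaldehyde
Conditions: toluene, 110 °C (sealed tube)
Reagents that add atoms: none
Why: Aromatic Claisen rearrangement ([3,3]) of the 1,1-dimethylallyl aryl ether, in which the only ortho position that can rearomatise lies between the ether oxygen and the methoxy group, so the prenyl chain and the free hydroxyl should arise exactly where C6 and C5 of the target need them.

Step 3
Reactants: 4 6-fluoro-2-hydroxy-4-methoxy-3-(3-methylbut-2-en-1-yl)benzaldehyde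
Product: 5 2-(1,3-dithian-2-yl)-3-fluoro-5-methoxy-6-(3-methylbut-2-en-1-yl)phenol
Conditions: propane-1,3-dithiol, BF3·OEt2 (cat.), CH2Cl2, −20 → 0 °C
Reagents that add atoms: propane-1,3-dithiol, SCCCS
Why: Lewis-acid-catalysed dithioacetalisation of an aromatic aldehyde (Corey–Seebach dithiane formation), run cold with catalytic acid to spare the acid-sensitive ortho-prenylphenol.

Step 4
Reactants: 5 2-(1,3-dithian-2-yl)-3-fluoro-5-methoxy-6-(3-methylbut-2-en-1-yl)phenol
Product: 6 2-[6-fluoro-4-methoxy-2-(methoxymethoxy)-3-(3-methylbut-2-en-1-yl)phenyl]-1,3-dithiane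
Conditions: NaH, DMF, 0 °C; MOMCl, 0 °C → rt
Reagents that add atoms: chloromethyl methyl ether (MOMCl), COCCl
Why: Williamson-type O-alkylation of the sodium phenoxide, the dithiane C–H being too weakly acidic for NaH; the methoxymethyl ether tolerates the organolithium and alkoxide conditions of step 7.

Step 5
Reactants: 7 2-bromo-1-(3,4,5-trimethoxyphenyl)ethan-1-one
Product: 8 (1R)-2-bromo-1-(3,4,5-trimethoxyphenyl)ethan-1-ol
Conditions: (R)-Me-CBS [(R)-1-methyl-3,3-diphenyltetrahydro-1H,3H-pyrrolo[1,2-c][1,3,2]oxazaborole] (10 mol %), BH3·SMe2, THF, 0 °C; MeOH quench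
Reagents that add atoms: none
Why: Corey–Bakshi–Shibata (CBS) reduction, in which the (R)-oxazaborolidine–borane complex, with the aryl group as the large substituent, should deliver hydride to the Si face of the ketone and so give the (R)-bromohydrin.

Step 6
Reactants: 8 (1R)-2-bromo-1-(3,4,5-trimethoxyphenyl)ethan-1-ol
Product: 9 (2R)-2-(3,4,5-trimethoxyphenyl)oxirane
Conditions: NaOH (aq., 2 M), THF, 0 °C → rt
Reagents that add atoms: none
Why: Intramolecular Williamson etherification (3-exo-tet) of the bromohydrin, in which no bond to the stereocentre is broken, so the (R) configuration is retained.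

Step 7
Reactants: 6 2-[6-fluoro-4-methoxy-2-(methoxymethoxy)-3-(3-methylbut-2-en-1-yl)phenyl]-1,3-dithiane; 9 (2R)-2-(3,4,5-trimethoxyphenyl)oxirane
Product: 13 (2S)-7-methoxy-5-(methoxymethoxy)-6-(3-methylbut-2-en-1-yl)-2-(3,4,5-trimethoxyphenyl)spiro[chromane-4,2'-[1,3]dithiane], via lithiated dithiane 10 (not isolated), via lithium alkoxide 11 (not isolated), via potassium alkoxide 12 (not isolated)
Conditions: n-BuLi, THF, −78 → −30 °C; then 9, DMPU, −78 → 0 °C; then KOt-Bu, 60 °C
Reagents that add atoms: none
Why: Proposed new method: n-BuLi removes the dithiane proton to give the acyl-anion equivalent 10 (Corey–Seebach umpolung of the future C4), which opens oxirane 9 by SN2 attack at its CH2 carbon (C3–C4 bond) and releases alkoxide 11; after lithium–potassium exchange the alkoxide 12, now within six-ring reach of the fluorine-bearing carbon, displaces fluoride by addition–elimination (SNAr) to make the O1–C8a bond. The closest known reaction types are the opening of terminal aryl oxiranes by 2-aryl-2-lithio-1,3-dithianes and the base-mediated closure of 3-(2-fluoroaryl)propan-1-ols to chromans, and what is new is their fusion in one flask into a [3+3] annulation on a non-activated, dithiane-bearing fluoroarene. Ring C closes in 6-exo-trig fashion at the arene carbon followed by loss of fluoride, helped by the quaternary dithiane carbon in the tether (Thorpe–Ingold effect) and by the two meta alkoxy groups, which activate C8a inductively. No stereocentre is created: C2 is the oxirane stereocentre, its C–O bond is never broken, and with C4 held as a thioketal no enolate exists that could open ring C, so the (R)-oxirane should be delivered as the (2S)-flavan. The step needs attack at the terminal rather than the benzylic oxirane carbon, secured by the bulk of the tertiary carbanion and the absence of a Lewis acid, and a single site of etherification, secured by the single fluorine and a tether that reaches only C8a. It also needs deprotonation at the dithiane carbon only, which the doubly sulfur-stabilised benzylic C–H, more acidic than the ring proton at C8 or the allylic protons of the prenyl group, should secure at −78 °C.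

Step 8
Reactants: 13 (2S)-7-methoxy-5-(methoxymethoxy)-6-(3-methylbut-2-en-1-yl)-2-(3,4,5-trimethoxyphenyl)spiro[chromane-4,2'-[1,3]dithiane]
Product: 14 (2S)-7-methoxy-5-(methoxymethoxy)-6-(3-methylbut-2-en-1-yl)-2-(3,4,5-trimethoxyphenyl)-2,3-dihydro-4H-chromen-4-one
Conditions: MeI, CaCO3, MeCN/H2O (9:1), 45 °C
Reagents that add atoms: water, O
Why: S-Methylation of the thioketal and hydrolysis of the thionium ion (stabilised by the ortho and para oxygen substituents of ring A) under carbonate-buffered, near-neutral conditions that should leave the prenyl alkene, the acetal and the C2 stereocentre untouched.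

Step 9
Reactants: 14 (2S)-7-methoxy-5-(methoxymethoxy)-6-(3-methylbut-2-en-1-yl)-2-(3,4,5-trimethoxyphenyl)-2,3-dihydro-4H-chromen-4-one
Product: 15 artoflavanone, (2S)-5-hydroxy-7-methoxy-6-(3-methylbut-2-en-1-yl)-2-(3,4,5-trimethoxyphenyl)-2,3-dihydro-4H-chromen-4-one
Conditions: HCl (cat.), MeOH, 0 °C → rt
Reagents that add atoms: none
Why: Acid-catalysed acetal exchange (methanolysis of the methoxymethyl ether), which is fast for the ether peri to the carbonyl and mild enough that ring C should not open, so C2 stays (S).

**Compound list**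

1 | 2,6-difluoro-4-methoxybenzaldehyde | COc1cc(F)c(C=O)c(F)c1 | starting material
2 | 2-methylbut-3-en-2-ol | CC(C)(O)C=C | starting material
3 | 2-fluoro-4-methoxy-6-[(2-methylbut-3-en-2-yl)oxy]benzaldehyde | COc1cc(F)c(C=O)c(OC(C)(C)C=C)c1 | intermediate
4 | 6-fluoro-2-hydroxy-4-methoxy-3-(3-methylbut-2-en-1-yl)benzaldehyde | COc1cc(F)c(C=O)c(O)c1CC=C(C)C | intermediate
5 | 2-(1,3-dithian-2-yl)-3-fluoro-5-methoxy-6-(3-methylbut-2-en-1-yl)phenol | COc1cc(F)c(C2SCCCS2)c(O)c1CC=C(C)C | intermediate
6 | 2-[6-fluoro-4-methoxy-2-(methoxymethoxy)-3-(3-methylbut-2-en-1-yl)phenyl]-1,3-dithiane | COCOc1c(CC=C(C)C)c(OC)cc(F)c1C1SCCCS1 | intermediate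
7 | 2-bromo-1-(3,4,5-trimethoxyphenyl)ethan-1-one | COc1cc(C(=O)CBr)cc(OC)c1OC | starting material
8 | (1R)-2-bromo-1-(3,4,5-trimethoxyphenyl)ethan-1-ol | COc1cc([C@@H](O)CBr)cc(OC)c1OC | intermediate
9 | (2R)-2-(3,4,5-trimethoxyphenyl)oxirane | COc1cc([C@@H]2CO2)cc(OC)c1OC | intermediate
10 | {2-[6-fluoro-4-methoxy-2-(methoxymethoxy)-3-(3-methylbut-2-en-1-yl)phenyl]-1,3-dithian-2-yl}lithium (lithiated dithiane, not isolated) | COCOc1c(CC=C(C)C)c(OC)cc(F)c1C1([Li])SCCCS1 | intermediate
11 | lithium (1S)-2-{2-[6-fluoro-4-methoxy-2-(methoxymethoxy)-3-(3-methylbut-2-en-1-yl)phenyl]-1,3-dithian-2-yl}-1-(3,4,5-trimethoxyphenyl)ethan-1-olate (not isolated) | [Li+].COCOc1c(CC=C(C)C)c(OC)cc(F)c1C1(C[C@H]([O-])c2cc(OC)c(OC)c(OC)c2)SCCCS1 | intermediate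
12 | potassium (1S)-2-{2-[6-fluoro-4-methoxy-2-(methoxymethoxy)-3-(3-methylbut-2-en-1-yl)phenyl]-1,3-dithian-2-yl}-1-(3,4,5-trimethoxyphenyl)ethan-1-olate (not isolated) | [K+].COCOc1c(CC=C(C)C)c(OC)cc(F)c1C1(C[C@H]([O-])c2cc(OC)c(OC)c(OC)c2)SCCCS1 | intermediate
13 | (2S)-7-methoxy-5-(methoxymethoxy)-6-(3-methylbut-2-en-1-yl)-2-(3,4,5-trimethoxyphenyl)spiro[chromane-4,2'-[1,3]dithiane] | COc1cc2c(c(OCOC)c1CC=C(C)C)C3(SCCCS3)C[C@@H](c3cc(OC)c(OC)c(OC)c3)O2 | intermediate
14 | (2S)-7-methoxy-5-(methoxymethoxy)-6-(3-methylbut-2-en-1-yl)-2-(3,4,5-trimethoxyphenyl)-2,3-dihydro-4H-chromen-4-one | COc1cc2c(c(OCOC)c1CC=C(C)C)C(=O)C[C@@H](c1cc(OC)c(OC)c(OC)c1)O2 | intermediate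
15 | artoflavanone, (2S)-5-hydroxy-7-methoxy-6-(3-methylbut-2-en-1-yl)-2-(3,4,5-trimethoxyphenyl)-2,3-dihydro-4H-chromen-4-one | COc1cc2c(c(O)c1CC=C(C)C)C(=O)C[C@@H](c1cc(OC)c(OC)c(OC)c1)O2 | target

**Step count**

Total steps: 9. Longest linear sequence: 7 steps (steps 1, 2, 3, 4, 7, 8, 9); the oxirane branch (steps 5, 6) joins at step 7.

**Steps most likely to fail**

1. Step 7 (proposed new method). The tethered alkoxide may fail to displace fluoride from the electron-rich, non-activated ring A, or base-induced migration of the prenyl double bond may outrun a slow closure. The fallback separates the two bond formations and changes the mechanism of the C–O closure from addition–elimination to elimination–addition, both being known reaction types. It sets out from 6 and 9: lithiation of 6 (n-BuLi, THF, −78 → −30 °C) and opening of 9 as before, then aqueous quench at 0 °C, would give the open-chain alcohol (1S)-2-{2-[6-fluoro-4-methoxy-2-(methoxymethoxy)-3-(3-methylbut-2-en-1-yl)phenyl]-1,3-dithian-2-yl}-1-(3,4,5-trimethoxyphenyl)ethan-1-ol F1. Treatment of this alcohol with LiTMP (lithium 2,2,6,6-tetramethylpiperidide, 2.2 equiv) in THF, −78 °C → rt, should deprotonate the hydroxyl and then the only ring proton (C8–H, flanked by F and OMe). Loss of LiF would give the C8–C8a aryne, which the tethered alkoxide can capture only at C8a (an attack that also places the aryl anion next to the methoxy group); protonation at C8 returns the route at 13.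

2. Step 1. The hindered tertiary alkoxide may add reversibly to the formyl group or act mainly as a base, so that substitution is slow, runs on to the diether, or is accompanied by premature ionisation or rearrangement of the tertiary allylic ether. The fallback brings in the side chain as an allyl group and converts it to prenyl by olefin metathesis. It sets out from 1: SNAr with sodium allyloxide (allyl alcohol, NaH, THF, 0 °C) would give 2-fluoro-4-methoxy-6-(prop-2-en-1-yloxy)benzaldehyde F2. Thermal Claisen rearrangement (N,N-diethylaniline, 190 °C) would give 6-fluoro-2-hydroxy-4-methoxy-3-(prop-2-en-1-yl)benzaldehyde F3. Cross-metathesis with 2-methylbut-2-ene (second-generation Grubbs catalyst RuCl2(=CHPh)(H2IMes)(PCy3), CH2Cl2, 40 °C) returns the route at 4.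

3. Step 3. Thioacetalisation of the hindered, hydrogen-bonded aldehyde may be slow enough that acid-promoted cyclisation of the prenyl chain onto the adjacent free hydroxyl (chroman formation) takes over. The fallback masks the phenol temporarily, which removes the internal nucleophile and the hydrogen bond that deactivates the aldehyde. It sets out from 4: acetylation (Ac2O, pyridine, rt) would give 3-fluoro-2-formyl-5-methoxy-6-(3-methylbut-2-en-1-yl)phenyl acetate F4. Dithioacetalisation (propane-1,3-dithiol, BF3·OEt2 cat., CH2Cl2, −40 → −20 °C) would give 2-(1,3-dithian-2-yl)-3-fluoro-5-methoxy-6-(3-methylbut-2-en-1-yl)phenyl acetate F5. Methanolysis of the acetate (K2CO3 cat., MeOH, rt) returns the route at 5.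

**Further compounds**

F1 | step 7 | (1S)-2-{2-[6-fluoro-4-methoxy-2-(methoxymethoxy)-3-(3-methylbut-2-en-1-yl)phenyl]-1,3-dithian-2-yl}-1-(3,4,5-trimethoxyphenyl)ethan-1-ol | COCOc1c(CC=C(C)C)c(OC)cc(F)c1C1(C[C@H](O)c2cc(OC)c(OC)c(OC)c2)SCCCS1
F2 | step 1 | 2-fluoro-4-methoxy-6-(prop-2-en-1-yloxy)benzaldehyde | C=CCOc1cc(OC)cc(F)c1C=O
F3 | step 1 | 6-fluoro-2-hydroxy-4-methoxy-3-(prop-2-en-1-yl)benzaldehyde | COc1cc(F)c(C=O)c(O)c1CC=C
F4 | step 3 | 3-fluoro-2-formyl-5-methoxy-6-(3-methylbut-2-en-1-yl)phenyl acetate | COc1cc(F)c(C=O)c(OC(C)=O)c1CC=C(C)C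
F5 | step 3 | 2-(1,3-dithian-2-yl)-3-fluoro-5-methoxy-6-(3-methylbut-2-en-1-yl)phenyl acetate | COc1cc(F)c(C2SCCCS2)c(OC(C)=O)c1CC=C(C)C
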